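**Retrosynthetic overview**
1. Numbering: C1 (CH–aryl), C2 (CH–CO2H), C3 (=C–CO2H), C4 (=CH), C4a/C8a (fusion carbons), O on C6 and C7, pendant ring primed. The target is an 8–8′/2–7′ cyclolignan triacid with an E aryl vinyl ether; it is unmasked last from a pentabenzyl ether, after hydrolysis of one imide and two methyl esters.
2. Key disconnection, C1–C2 and C1–C8a in one flask: auxiliary-controlled boron aldol of a Stobbe-derived arylidene-succinate imide with the pendant aldehyde, then acid. The aldolate ionises to a para-benzyloxybenzyl (quinone-methide-type) cation that ring A traps, as in the 2–7′ closure of lignan biosynthesis; both carbinol epimers converge.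
3. Enabling feature: O–C4′ of the pendant ring is para to C1 (C1 can become a quinone-methide-type cation), O–C6 is para to C8a (C8a is the nucleophilic arene carbon), and C2–H is α to a carboxyl (C2 is an enolate carbon; the auxiliary sets it and it then directs C1 trans).
4. Pendant aldehyde: dibromo-olefination of 3,4-bis(benzyloxy)benzaldehyde, site-selective copper C–O coupling with 4-(benzyloxy)-3-hydroxybenzaldehyde (aryloxy enters trans to aryl), palladium methoxycarbonylation with retention (fixes the E enol ether). Ring-A partner: Stobbe condensation, then N-acylation of (R)-4-benzyloxazolidinone.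
5. Order of rings: the three benzene rings are bought; the cyclohexadiene ring C1–C2–C3–C4–C4a–C8a is the only ring of the skeleton that is made and it is closed last; the oxazolidinone is a temporary auxiliary ring, cleaved afterwards.

Key step: step 6

Assumption: the configuration is taken exactly as drawn (ring 1R,2S = 1,2-trans; enol ether E = aryloxy trans to the catechol ring), and the two benzyl-protected aldehydes, dimethyl succinate and (R)-4-benzyl-1,3-oxazolidin-2-one are treated as catalogue chemicals.

Step 1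
Reactants: 1 3,4-bis(benzyloxy)benzaldehyde
Product: 2 1,2-bis(benzyloxy)-4-(2,2-dibromoethenyl)benzene
Conditions: CBr4, PPh3, Zn, CH2Cl2, 0 °C → rt
Reagents that add atoms: carbon tetrabromide, BrC(Br)(Br)Br
Why: Ramirez dibromo-olefination (first stage of the Corey–Fuchs sequence) with the ylide Ph3P=CBr2 made in situ converts the aromatic aldehyde into the 1,1-dibromoalkene under neutral conditions that leave the aryl benzyl ethers untouched, and no stereocentre or alkene geometry is at stake.

Step 2
Reactants: 2 1,2-bis(benzyloxy)-4-(2,2-dibromoethenyl)benzene; 3 4-(benzyloxy)-3-hydroxybenzaldehyde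
Product: 4 4-(benzyloxy)-3-{[(Z)-2-[3,4-bis(benzyloxy)phenyl]-1-bromoethenyl]oxy}benzaldehyde (aryloxy trans to the dibenzyloxyphenyl ring; Br cis to it)
Conditions: CuI (10 mol%), 1,10-phenanthroline (20 mol%), K3PO4, toluene, 80 °C
Reagents that add atoms: none
Why: Ullmann-type copper-catalysed C–O coupling of a 1,1-dibromoalkene with a phenol is site-selective for the less hindered C–Br bond trans to the β-aryl group, so the aryloxy group should enter trans to the dibenzyloxyphenyl ring and the reaction should stop at the (Z)-bromoenol ether because the weak phosphate base does not dehydrobrominate it; the aldehyde of 3 is a spectator.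

Step 3
Reactants: 4 the (Z)-bromoenol ether aldehyde
Product: 5 methyl (E)-2-[2-(benzyloxy)-5-formylphenoxy]-3-[3,4-bis(benzyloxy)phenyl]prop-2-enoate (CO2Me cis to the aryl ring; aryloxy trans to it)
Conditions: CO (1 atm), Pd(OAc)2 (5 mol%), Xantphos, Et3N, MeOH/DMF, 60 °C
Reagents that add atoms: carbon monoxide, [C-]#[O+]; methanol, CO
Why: Palladium-catalysed alkoxycarbonylation (Heck carbonylation) of an alkenyl bromide proceeds with retention of configuration, so CO2Me should take the place of bromine cis to the aryl ring and fix the E enol ether, while the aryl aldehyde and the benzyl ethers are inert at this temperature.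

Step 4
Reactants: 1 3,4-bis(benzyloxy)benzaldehyde; 6 dimethyl succinate
Product: 7 (E)-4-[3,4-bis(benzyloxy)phenyl]-3-(methoxycarbonyl)but-3-enoic acid (aryl trans to CO2Me)
Conditions: NaOMe, MeOH, reflux; then aq HCl
Reagents that add atoms: none
Why: Stobbe condensation (aldol addition, lactonisation to the paraconic ester, E1cB ring opening) delivers the half-ester with the free acid on the CH2 carbon (future C2) and the ester on the alkylidene carbon (future C3), the E alkene with aryl trans to CO2Me being the thermodynamic product.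

Step 5
Reactants: 7 the Stobbe half-ester; 8 (R)-4-benzyl-1,3-oxazolidin-2-one
Product: 10 methyl (E)-2-[3,4-bis(benzyloxy)benzylidene]-4-[(4R)-4-benzyl-2-oxo-1,3-oxazolidin-3-yl]-4-oxobutanoate, via mixed pivalic anhydride 9 (not isolated)
Conditions: PivCl, Et3N, THF, −20 °C; then 8, LiCl, −20 °C → rt
Reagents that add atoms: none
Why: N-Acylation of the Evans oxazolidinone through the mixed pivalic anhydride (Et3N/LiCl protocol) is standard for unsaturated acids and leaves the conjugated alkene and the methyl ester untouched, the only stereocentre being bought with the auxiliary.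

Step 6
Reactants: 10 the (R)-oxazolidinone imide; 5 the pendant enol-ether aldehyde
Product: 13 methyl (1R,2S)-2-{[(4R)-4-benzyl-2-oxo-1,3-oxazolidin-3-yl]carbonyl}-6,7-bis(benzyloxy)-1-{4-(benzyloxy)-3-[((E)-2-[3,4-bis(benzyloxy)phenyl]-1-(methoxycarbonyl)ethenyl)oxy]phenyl}-1,2-dihydronaphthalene-3-carboxylate (1,2-trans), via boron dienolate 11 (not isolated), via boron syn-aldolate 12 (not isolated)
Conditions: Bu2BOTf (1.2 equiv), i-Pr2NEt (1.4 equiv), CH2Cl2, −78 → 0 °C; 5, −78 → 0 °C; then TFA (20 equiv), 0 °C → rt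
Reagents that add atoms: none
Why: Bu2BOTf/i-Pr2NEt gives the (Z)-boron dienolate 11, which adds through its α-carbon (C2) to aldehyde 5 in a Zimmerman–Traxler chair to give syn-aldolate 12; TFA then ionises the C1–O bond to a para-benzyloxybenzyl (quinone-methide-type) cation, C8a of ring A captures it in a Friedel–Crafts closure, and loss of H+ re-aromatises to 13. The closest known reaction types are the Evans syn-aldol and the acid-mediated cyclodehydration of α-(α-hydroxybenzyl) arylidenesuccinates to trans-1-aryl-1,2-dihydronaphthalene-2,3-dicarboxylates, here run in one flask; the ring-closing half copies the 2–7′ closure of the 8–8′-linked quinone methide in cyclolignan biosynthesis. The one ring closed is the six-membered C1–C2–C3–C4–C4a–C8a ring, by 6-exo-trig attack of arene carbon C8a on the exocyclic C1=C1′ bond of the cation (the arene C4a=C8a bond ends up inside the ring). C2 is set by the (R)-4-benzyl auxiliary: the aldehyde approaches the enolate face away from the benzyl group in the dipole-minimised chair, which makes the α-carbon R in 12 and, with the changed CIP ranking, S in 13. C1 is set by C2: the cation is planar, so both carbinol epimers converge, and the aryl group should end up anti to the C2 acyl group (1,2-trans, 1R). The step needs α- over γ-attack of the dienolate (closed boron transition state), ring closure over E1 loss of H-2 to the diene (fast intramolecular capture by an arene carbon para to the C6 benzyloxy group) and para- over ortho-arylation (C8a is para to O–C6 and unhindered, whereas the other ortho carbon lies between the side chain and O–C6).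

Step 7
Reactants: 13 the cyclised imide diester
Product: 15 (1R,2S)-6,7-bis(benzyloxy)-1-{4-(benzyloxy)-3-[((E)-2-[3,4-bis(benzyloxy)phenyl]-1-carboxyethenyl)oxy]phenyl}-1,2-dihydronaphthalene-2,3-dicarboxylic acid, via monoacid diester 14 (not isolated)
Conditions: LiOH, H2O2, THF/H2O, 0 °C; Na2SO3; then LiOH, THF/MeOH/H2O, rt → 45 °C, argon; aq HCl
Reagents that add atoms: hydrogen peroxide, OO; lithium hydroxide, [Li+].[OH-]
Why: Evans hydroperoxide cleavage (the α-effect nucleophile attacks the exocyclic imide carbonyl and is too weakly basic to epimerise C2) is followed by hydroxide saponification of the two methyl esters, which should be safe for the stereocentres because C2 then carries a carboxylate and C1 is not acidic, while benzyl ethers and the aryl vinyl ether are base-stable.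

Step 8
Reactants: 15 the pentabenzyl triacid
Product: 16 (1R,2S)-1-{3-[((E)-1-carboxy-2-(3,4-dihydroxyphenyl)ethenyl)oxy]-4-hydroxyphenyl}-6,7-dihydroxy-1,2-dihydronaphthalene-2,3-dicarboxylic acid (target)
Conditions: BCl3, C6HMe5, CH2Cl2, −78 → −40 °C, argon; then THF/H2O
Reagents that add atoms: none
Why: Lewis-acid debenzylation with BCl3 and pentamethylbenzene as a non-basic cation scavenger cleaves aryl benzyl ethers at low temperature without any reduction, so the C3=C4 alkene, the E enol ether and both stereocentres should survive where hydrogenolysis would not.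

**Compound list**
1 | 3,4-bis(benzyloxy)benzaldehyde | O=Cc1ccc(OCc2ccccc2)c(OCc2ccccc2)c1 | starting material
2 | 1,2-bis(benzyloxy)-4-(2,2-dibromoethenyl)benzene | BrC(Br)=Cc1ccc(OCc2ccccc2)c(OCc2ccccc2)c1 | intermediate
3 | 4-(benzyloxy)-3-hydroxybenzaldehyde | O=Cc1ccc(OCc2ccccc2)c(O)c1 | starting material
4 | 4-(benzyloxy)-3-{[(Z)-2-[3,4-bis(benzyloxy)phenyl]-1-bromoethenyl]oxy}benzaldehyde (aryloxy trans to aryl) | O=Cc1ccc(OCc2ccccc2)c(O/C(Br)=C/c2ccc(OCc3ccccc3)c(OCc3ccccc3)c2)c1 | intermediate
5 | methyl (E)-2-[2-(benzyloxy)-5-formylphenoxy]-3-[3,4-bis(benzyloxy)phenyl]prop-2-enoate | O=Cc1ccc(OCc2ccccc2)c(O/C(=C/c2ccc(OCc3ccccc3)c(OCc3ccccc3)c2)C(=O)OC)c1 | intermediate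
6 | dimethyl succinate | COC(=O)CCC(=O)OC | starting material
7 | (E)-4-[3,4-bis(benzyloxy)phenyl]-3-(methoxycarbonyl)but-3-enoic acid | COC(=O)/C(=C/c1ccc(OCc2ccccc2)c(OCc2ccccc2)c1)CC(=O)O | intermediate
8 | (R)-4-benzyl-1,3-oxazolidin-2-one | O=C1N[C@H](Cc2ccccc2)CO1 | starting material
9 | mixed pivalic anhydride of 7 | COC(=O)/C(=C/c1ccc(OCc2ccccc2)c(OCc2ccccc2)c1)CC(=O)OC(=O)C(C)(C)C | intermediate (not isolated)
10 | methyl (E)-2-[3,4-bis(benzyloxy)benzylidene]-4-[(4R)-4-benzyl-2-oxo-1,3-oxazolidin-3-yl]-4-oxobutanoate | COC(=O)/C(=C/c1ccc(OCc2ccccc2)c(OCc2ccccc2)c1)CC(=O)N1C(=O)OC[C@H]1Cc1ccccc1 | intermediate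
11 | (Z)-dibutylboron dienolate of 10 (O–B cis to the vinyl substituent) | CCCCB(CCCC)O/C(=C\C(=C/c1ccc(OCc2ccccc2)c(OCc2ccccc2)c1)C(=O)OC)N1C(=O)OC[C@H]1Cc1ccccc1 | intermediate (not isolated)
12 | dibutylboron syn-aldolate from 11 and 5 (imide α-carbon R, O-boryl carbinol carbon R) | COC(=O)/C(=C/c1ccc(OCc2ccccc2)c(OCc2ccccc2)c1)[C@@H](C(=O)N1C(=O)OC[C@H]1Cc1ccccc1)[C@@H](OB(CCCC)CCCC)c1ccc(OCc2ccccc2)c(O/C(=C/c2ccc(OCc3ccccc3)c(OCc3ccccc3)c2)C(=O)OC)c1 | intermediate (not isolated)
13 | methyl (1R,2S)-2-{[(4R)-4-benzyl-2-oxo-1,3-oxazolidin-3-yl]carbonyl}-6,7-bis(benzyloxy)-1-{4-(benzyloxy)-3-[((E)-2-[3,4-bis(benzyloxy)phenyl]-1-(methoxycarbonyl)ethenyl)oxy]phenyl}-1,2-dihydronaphthalene-3-carboxylate | COC(=O)C1=Cc2cc(OCc3ccccc3)c(OCc3ccccc3)cc2[C@@H](c2ccc(OCc3ccccc3)c(O/C(=C/c3ccc(OCc4ccccc4)c(OCc4ccccc4)c3)C(=O)OC)c2)[C@@H]1C(=O)N1C(=O)OC[C@H]1Cc1ccccc1 | intermediate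
14 | (1R,2S)-6,7-bis(benzyloxy)-1-{4-(benzyloxy)-3-[((E)-2-[3,4-bis(benzyloxy)phenyl]-1-(methoxycarbonyl)ethenyl)oxy]phenyl}-3-(methoxycarbonyl)-1,2-dihydronaphthalene-2-carboxylic acid | COC(=O)C1=Cc2cc(OCc3ccccc3)c(OCc3ccccc3)cc2[C@@H](c2ccc(OCc3ccccc3)c(O/C(=C/c3ccc(OCc4ccccc4)c(OCc4ccccc4)c3)C(=O)OC)c2)[C@@H]1C(=O)O | intermediate (not isolated)
15 | (1R,2S)-6,7-bis(benzyloxy)-1-{4-(benzyloxy)-3-[((E)-2-[3,4-bis(benzyloxy)phenyl]-1-carboxyethenyl)oxy]phenyl}-1,2-dihydronaphthalene-2,3-dicarboxylic acid | O=C(O)C1=Cc2cc(OCc3ccccc3)c(OCc3ccccc3)cc2[C@@H](c2ccc(OCc3ccccc3)c(O/C(=C/c3ccc(OCc4ccccc4)c(OCc4ccccc4)c3)C(=O)O)c2)[C@@H]1C(=O)O | intermediate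
16 | (1R,2S)-1-{3-[((E)-1-carboxy-2-(3,4-dihydroxyphenyl)ethenyl)oxy]-4-hydroxyphenyl}-6,7-dihydroxy-1,2-dihydronaphthalene-2,3-dicarboxylic acid | O=C(O)C1=Cc2cc(O)c(O)cc2[C@@H](c2ccc(O)c(O/C(=C/c3ccc(O)c(O)c3)C(=O)O)c2)[C@@H]1C(=O)O | target

**Step count and risks**
Total steps: 8. Longest linear sequence: 6 steps (1, 2, 3, 6, 7, 8).

Steps most likely to fail:

Step 6. The benzylic cation may be diverted into E1 loss of H-2 (the imide α-proton is acidic) to give the bis-arylidene diene, or the aldolate may revert or close with incomplete trans control in the presence of boron and ammonium salts. The fallback sets out from 10 and 5 and comes back at 15. The aldol is stopped at the aldolate and worked up oxidatively (pH 7 buffer, MeOH, H2O2, 0 °C) to give the isolated syn-aldol imide F1. The auxiliary is exchanged for a methyl ester with MeOMgBr in MeOH at 0 °C to give the hydroxy diester F2, the classical substrate class for acid cyclodehydration to trans-1-aryl-1,2-dihydronaphthalene-2,3-diesters, with a less acidic H-2. TFA in CH2Cl2 at 0 °C should then close the ring to the cyclised triester F3, and LiOH in THF/MeOH/H2O saponifies all three methyl esters to rejoin the route at 15.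

Step 2. Site control in the copper coupling may be lost, through a second substitution to the ketene acetal, dehydrobromination to the ynol ether, or sluggish coupling of the ortho-alkoxy phenol. The fallback sets out from 1 and 3 and comes back at 5, bypassing steps 2 and 3. Aldehyde 1 is olefinated with methyl bromo[bis(2,2,2-trifluoroethoxy)phosphoryl]acetate (t-BuOK, 18-crown-6, THF, −78 °C; a Still–Gennari-type Horner–Wadsworth–Emmons reagent that places the ester cis to the aryl group) to give the (E)-α-bromoacrylate F4. Ullmann-type coupling of the bromoacrylate with phenol 3 (CuI, N,N-dimethylglycine, Cs2CO3, dioxane, 70 °C) should replace bromine by the aryloxy group with retention and give 5 directly.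

Step 8. Ether cleavage may be incomplete because the triacid precipitates and chelates boron, the liberated catechol rings may be C-benzylated, or the enol ether geometry may drift under acid. The fallback sets out from 14 and comes back at 16. Step 7 is stopped after the sulfite quench and 14 is isolated; debenzylation (BCl3, C6HMe5, CH2Cl2, −78 °C) is run on this lipophilic, CH2Cl2-soluble compound to give the pentaphenol dimethyl ester F5. The two methyl esters are then cleaved last under non-oxidising conditions (LiOH in degassed THF/H2O under argon with sodium ascorbate, or pig-liver esterase at pH 7.5) to give 16.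

Further compounds
F1 | step 6 | isolated syn-aldol imide (free alcohol of 12; imide α-carbon R, carbinol carbon R) | COC(=O)/C(=C/c1ccc(OCc2ccccc2)c(OCc2ccccc2)c1)[C@@H](C(=O)N1C(=O)OC[C@H]1Cc1ccccc1)[C@@H](O)c1ccc(OCc2ccccc2)c(O/C(=C/c2ccc(OCc3ccccc3)c(OCc3ccccc3)c2)C(=O)OC)c1
F2 | step 6 | dimethyl (2R,3E)-2-{(R)-[4-(benzyloxy)-3-(((E)-2-[3,4-bis(benzyloxy)phenyl]-1-(methoxycarbonyl)ethenyl)oxy)phenyl](hydroxy)methyl}-3-[3,4-bis(benzyloxy)benzylidene]butanedioate | COC(=O)/C(=C/c1ccc(OCc2ccccc2)c(OCc2ccccc2)c1)[C@@H](C(=O)OC)[C@@H](O)c1ccc(OCc2ccccc2)c(O/C(=C/c2ccc(OCc3ccccc3)c(OCc3ccccc3)c2)C(=O)OC)c1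
F3 | step 6 | dimethyl (1R,2S)-6,7-bis(benzyloxy)-1-{4-(benzyloxy)-3-[((E)-2-[3,4-bis(benzyloxy)phenyl]-1-(methoxycarbonyl)ethenyl)oxy]phenyl}-1,2-dihydronaphthalene-2,3-dicarboxylate | COC(=O)C1=Cc2cc(OCc3ccccc3)c(OCc3ccccc3)cc2[C@@H](c2ccc(OCc3ccccc3)c(O/C(=C/c3ccc(OCc4ccccc4)c(OCc4ccccc4)c3)C(=O)OC)c2)[C@@H]1C(=O)OC
F4 | step 2 | methyl (E)-3-[3,4-bis(benzyloxy)phenyl]-2-bromoprop-2-enoate (Br trans to aryl) | Br/C(=C/c1ccc(OCc2ccccc2)c(OCc2ccccc2)c1)C(=O)OC
F5 | step 8 | (1R,2S)-6,7-dihydroxy-1-{4-hydroxy-3-[((E)-2-(3,4-dihydroxyphenyl)-1-(methoxycarbonyl)ethenyl)oxy]phenyl}-3-(methoxycarbonyl)-1,2-dihydronaphthalene-2-carboxylic acid | COC(=O)C1=Cc2cc(O)c(O)cc2[C@@H](c2ccc(O)c(O/C(=C/c3ccc(O)c(O)c3)C(=O)OC)c2)[C@@H]1C(=O)O
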